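The runs come from a simulation on assumed constants, noise included.

The flask asked about holds half the charge of the theta run, at the same loading of precatalyst and the same dosing time, so a quick number has to come from that one run.

| setting | theta | flask |
|---|---|---|
| starting material | 0.10 M (fed, over 40 s) | 0.050 M (fed, over 40 s) |
| precatalyst | 0.01 mol% | 0.01 mol% |
| remark | run made earlier |  |
| time |  | 3.0 min |

theta run (percent of the starting material charged)

| time / s | product / % | starting material / % |
|---|---|---|
| 10.0 | 1 | 24 |
| 20.0 | 3 | 48 |
| 30.0 | 19 | 59 |
| 40.0 | 35 | 69 |
| 50.0 | 51 | 48 |

(each reading ± 2 percentage points)

- concentration of product at 3.0 min, in M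
- concentration of starting material at 3.0 min, in M

- the numbers in the tables scatter by 2 percentage points (one standard deviation)
- reactions considered so far: precatalyst -> enzyme; enzyme <-> dormant form; starting material + enzyme -> product + enzyme
- percentages count the whole charge, also what has not yet gone in
- no earlier run changes the charge of precatalyst; that part of a forecast is a guess

Between 30.0 s and 50.0 s, the theta run gained product from 19% to 51%, while starting material read 59% and 48% at the two ends. Replacing the curve by its mean gives a reading of 0.0299 /s for the mean specific rate: product gained per second over a stretch, divided by the mean of starting material at its two ends, a pseudo-first-order constant. Half the charge at the same loading means half the catalyst, so the guess for the new flask is 0.0150 /s. With the feed replaced by one shot at its mean time, 20.0 s, this reckoning leaves 9.14% of the charge, or 0.00457 M of starting material and 0.0454 M of product. The forecast gives 0.044 M of product and 0.006 M of starting material, so its [starting material] stands higher than this reckoning's, and it warns: “Saturation can't be excluded, because starting material varies little”.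

At 3.0 min the flask gives 0.0393 M of product and 0.0107 M of starting material.

    precatalyst → enzyme (k = 0.00820 /s)
    enzyme ⇌ dormant form (K = 1.70, k = 0.00920 /s)
    starting material + enzyme → product + enzyme, rate k3*[starting material]^2.5*[enzyme]/(1 + ([starting material]/Kh3)^2.5) (49.0 mM, k = 2.30 × 10⁶ /M².5/s)

From the shot to 3.0 min, the flask's mean specific rate is 0.00810 /s, lower than the 0.0104 /s that the reckoning's 9.14% gives when read the same way. The neighbour flask with 0.020 M of starting material, at the same loading, gives a lower 0.00281 /s. In the flask, drawing out the feed makes next to no difference to [product]. The flask has not come to rest at 3.0 min: from there to 30.0 min its mean specific rate is 8.48 × 10⁻⁴ /s, lower still, yet [product] climbs to 0.0480 M and [starting material] falls to 0.00198 M.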